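**Plan**

- Retrosynthesis: the C5' propenol is cut at its C=C (Wittig, ester reduction) back to a C5' aldehyde. Then O1–C2 (ring B) and O1'–C2' (ring D) are cut together to an open-chain triphenol. Its C2–C3 and C2'–C3' bonds are cut to benzylic bromides plus one arylacetyl imide, made from 5-iodovanillin and dimethyl malonate.
- Enabling feature: C2 of ring B (O1–C2–C3–C3a–C7a on arene C, carrying guaiacyl ring A) is para to the ring A hydroxyl. C2' of ring D (the primed copy on arene E, bonded to C5 of arene C) is para to O1. With both rings open, each is a CH2 para to a free phenol, oxidisable to a p-quinone methide beside a phenol.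
- Forward: imide 11 is alkylated as its sodium enolate with the ring A bromide, its silyloxymethyl arm becomes CH2Br, and a second molecule of 11 is alkylated with it as its lithium enolate. Reduction and unmasking give the triphenol; DDQ closes ring D and then, in relay, ring B; the side chain is completed last.
- Stereochemistry: C3 and C3' come from two Evans alkylations with (S)-4-benzyl-2-oxazolidinone. C2 and C2' are set in the DDQ step, trans to C3 and C3'. The alkene is E from a stabilised ylide.

Key step: step 16

Remark: alcohol 12 is taken as a purchased material, and in the DDQ step the more electron-rich arene C phenol is assumed to be oxidised before the ring A phenol.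

**Route**

Step 1
Reactants: 1 5-iodovanillin
Product: 2 4-(benzyloxy)-3-iodo-5-methoxybenzaldehyde
Conditions: BnBr, K2CO3, DMF, rt
Reagents that add atoms: benzyl bromide, BrCc1ccccc1
Why: Williamson etherification of the acidic phenol should be clean, and the benzyl ether survives every later base, hydride and fluoride step.

Step 2
Reactants: 2 4-(benzyloxy)-3-iodo-5-methoxybenzaldehyde
Product: 3 [4-(benzyloxy)-3-iodo-5-methoxyphenyl]methanol
Conditions: NaBH4, MeOH/THF, 0 °C
Reagents that add atoms: none
Why: Borohydride reduction of the aryl aldehyde masks the formyl carbon as a benzylic alcohol and leaves the aryl iodide and benzyl ether alone.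

Step 3
Reactants: 3 [4-(benzyloxy)-3-iodo-5-methoxyphenyl]methanol
Product: 4 benzylic triisopropylsilyl ether of 3
Conditions: i-Pr3SiCl, imidazole, DMF, rt
Reagents that add atoms: chlorotriisopropylsilane, CC(C)[Si](Cl)(C(C)C)C(C)C
Why: Silylation of the primary alcohol gives a bulky silyl ether that should survive carbonate at 70 °C, hot hydroxide, brief pH 3 and amide bases, and leaves later with fluoride.

Step 4
Reactants: 4 benzylic triisopropylsilyl ether of 3; 5 dimethyl malonate
Product: 6 dimethyl 2-[2-(benzyloxy)-3-methoxy-5-(triisopropylsilyloxymethyl)phenyl]malonate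
Conditions: CuI (10 mol %), 2-picolinic acid (20 mol %), Cs2CO3, 1,4-dioxane, 70 °C
Reagents that add atoms: none
Why: Copper-catalysed Hurtley-type arylation of the malonate anion by the aryl iodide should place the two-carbon acid precursor ortho to the benzyloxy group, the ethers being inert to Cs2CO3.

Step 5
Reactants: 6 dimethyl arylmalonate
Product: 8 2-[2-(benzyloxy)-3-methoxy-5-(triisopropylsilyloxymethyl)phenyl]acetic acid, via arylmalonic acid 7 (not isolated)
Conditions: NaOH, MeOH/H2O, 60 °C; NaHSO4 aq to pH 3, 0 °C; toluene, 90 °C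
Reagents that add atoms: sodium hydroxide, [Na+].[OH-]
Why: Saponification followed by thermal decarboxylation of the arylmalonic acid (malonic ester synthesis) should leave the arylacetic acid, the silyl ether tolerating hydroxide and the short cold acidification.

Step 6
Reactants: 8 arylacetic acid; 9 (S)-4-benzyl-2-oxazolidinone
Product: 11 (4S)-4-benzyl-3-{2-[2-(benzyloxy)-3-methoxy-5-(triisopropylsilyloxymethyl)phenyl]acetyl}oxazolidin-2-one, via mixed pivalic anhydride 10 (not isolated)
Conditions: t-BuCOCl, Et3N, THF, −20 °C; then 9, LiCl, −20 °C → rt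
Reagents that add atoms: none
Why: N-Acylation of the oxazolidinone through the mixed pivalic anhydride (LiCl/Et3N imide preparation) should work because the hindered pivaloyl carbonyl steers the auxiliary nitrogen to the arylacetyl carbonyl.

Step 7
Reactants: 12 [4-(benzyloxy)-3-methoxyphenyl]methanol
Product: 13 4-(benzyloxy)-3-methoxybenzyl bromide
Conditions: PBr3, Et2O, 0 °C
Reagents that add atoms: phosphorus tribromide, BrP(Br)Br
Why: Bromination of an electron-rich benzylic alcohol with PBr3 is routine, and the bromide is used without storage.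

Step 8
Reactants: 11 arylacetyl imide; 13 4-(benzyloxy)-3-methoxybenzyl bromide
Product: 15 (4S)-4-benzyl-3-[(2S)-2-aryl-3-(4-benzyloxy-3-methoxyphenyl)propanoyl]oxazolidin-2-one (aryl = arene C unit of 11), via sodium Z-enolate 14 (not isolated)
Conditions: NaN(SiMe3)2, THF, −78 °C; then 13, −78 → −30 °C
Reagents that add atoms: none
Why: Evans asymmetric alkylation, in which the chelated Z enolate is shielded on one face by the auxiliary benzyl group so the bromide enters from the other face and sets the future C3 as S, the α-branched product resisting re-enolisation through allylic 1,3-strain.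

Step 9
Reactants: 15 mono-imide silyl ether
Product: 16 benzylic alcohol of 15 (CH2OH para to the arene C benzyloxy group)
Conditions: HF·pyridine, pyridine/THF, 0 °C → rt
Reagents that add atoms: none
Why: Fluoride desilylation in a non-basic medium should free the benzylic alcohol without touching the epimerisable imide centre or the benzyl ethers.

Step 10
Reactants: 16 benzylic alcohol
Product: 17 benzylic bromide of 16
Conditions: CBr4, PPh3, CH2Cl2, 0 °C
Reagents that add atoms: carbon tetrabromide, BrC(Br)(Br)Br
Why: The Appel reaction converts the benzylic alcohol to the bromide under neutral conditions that spare the imide and its stereocentre.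

Step 11
Reactants: 11 arylacetyl imide; 17 benzylic bromide
Product: 19 bis-imide (both α-carbons S; arene E unit still carrying the silyloxymethyl group), via lithium Z-enolate 18 (not isolated)
Conditions: 11 (1.3 equiv), LiN(SiMe3)2 (1.25 equiv), THF, −78 °C; then 17, −78 → −10 °C
Reagents that add atoms: none
Why: A second Evans asymmetric alkylation on the same enolate face sets the future C3' as S, and the lithium enolate is chosen here because it is less basic and more tightly chelated than the sodium one, so it should leave the α-branched imide already present in 17 (itself shielded from enolisation by allylic 1,3-strain) untouched while still being alkylated by this very electron-rich benzylic bromide.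

Step 12
Reactants: 19 bis-imide
Product: 20 (S,S)-diol (tris-benzyl ether, silyl ether retained)
Conditions: LiBH4, THF/MeOH, 0 °C → rt
Reagents that add atoms: none
Why: Reductive cleavage of N-acyl oxazolidinones with LiBH4 (hydride attack at the exocyclic carbonyl) should turn both imides into primary alcohols without disturbing the stereocentres and return the auxiliary.

Step 13
Reactants: 20 diol silyl ether
Product: 21 triol (benzylic CH2OH on arene E)
Conditions: Bu4NF, THF, 0 °C → rt
Reagents that add atoms: none
Why: Fluoride desilylation of the remaining silyl ether is routine and the benzyl ethers are inert.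

Step 14
Reactants: 21 triol
Product: 22 tris-benzyl diol aldehyde
Conditions: MnO2, CH2Cl2, rt
Reagents that add atoms: none
Why: MnO2 oxidation is selective for the benzylic alcohol, so the aldehyde should form while the two aliphatic primary alcohols stay untouched.

Step 15
Reactants: 22 tris-benzyl diol aldehyde
Product: 23 open-chain triphenol diol aldehyde
Conditions: H2 (1 atm), 10% Pd/C, EtOAc, rt
Reagents that add atoms: none
Why: Catalytic hydrogenolysis of the three aryl benzyl ethers should be faster than reduction of the electron-rich aryl aldehyde in ethyl acetate, provided the reaction is stopped once the last ether is gone.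

Step 16
Reactants: 23 open-chain triphenol diol aldehyde
Product: 27 bis(dihydrobenzofuran) aldehyde (2R,3S,2'R,3'S), via arene C quinone methide 24 (not isolated), via ring D phenol 25 (not isolated), via ring A quinone methide 26 (not isolated)
Conditions: DDQ (2.1 equiv, two portions), 1,4-dioxane, 10 °C → rt
Reagents that add atoms: none
Why: DDQ removes hydride from the CH2 para to the arene C hydroxyl to give p-quinone methide 24, whose methide carbon (future C2') is attacked by the arene E phenol in a 5-exo-trig oxa-conjugate addition that closes ring D and re-aromatises arene C to phenol 25; the second equivalent oxidises the CH2 para to the ring A hydroxyl to methide 26, and the regenerated arene C hydroxyl adds 5-exo-trig to close ring B. The closest known reaction is the DDQ dehydrogenative cyclisation of a 4-alkylphenol bearing a neighbouring phenol (phenylcoumaran and pterocarpan ring closure through a p-quinone methide), here run twice in relay. C2' is set trans to the hydroxymethyl group on C3' and C2 trans to that on C3, because the phenol adds to the methide face away from the existing substituent and because each closure is reversible while a para hydroxyl is free, so the more stable 2,3-trans rings should accumulate. Site selectivity rests on the substrate: only these two CH2 groups are para to free phenols, the arene E phenol is para to the formyl group and has no benzylic hydrogen to lose, and the aliphatic hydroxyls could only close four-membered rings. Over-oxidation to benzofurans is held back by one equivalent of DDQ per ring at or below room temperature in a non-nucleophilic solvent.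

Step 17
Reactants: 27 bis(dihydrobenzofuran) aldehyde; 28 ethyl (triphenylphosphoranylidene)acetate
Product: 29 ethyl (E)-acrylate at C5'
Conditions: 28 (2.5 equiv), CH2Cl2, rt → 40 °C
Reagents that add atoms: none
Why: Wittig olefination with a stabilised ylide should give the E-acrylate, the ylide being too weakly basic to open the dihydrofuran rings and indifferent to the free hydroxyls.

Step 18
Reactants: 29 ethyl (E)-acrylate
Product: 30 target CNP0250921.1
Conditions: i-Bu2AlH (7 equiv), CH2Cl2/THF, −78 → −20 °C; aq. KNaC4H4O6 work-up
Reagents that add atoms: none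
Why: 1,2-Reduction of the α,β-unsaturated ester by excess i-Bu2AlH (the phenol and alcohols are first taken up as aluminium alkoxides) should give the E-allylic alcohol, and the neutral tartrate work-up protects the acid-sensitive cinnamyl alcohol.

**Compound list**

1 | 5-iodovanillin (4-hydroxy-3-iodo-5-methoxybenzaldehyde) | COc1cc(C=O)cc(I)c1O | starting material
2 | 4-(benzyloxy)-3-iodo-5-methoxybenzaldehyde | COc1cc(C=O)cc(I)c1OCc1ccccc1 | intermediate
3 | [4-(benzyloxy)-3-iodo-5-methoxyphenyl]methanol | COc1cc(CO)cc(I)c1OCc1ccccc1 | intermediate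
4 | {[4-(benzyloxy)-3-iodo-5-methoxyphenyl]methoxy}triisopropylsilane | COc1cc(CO[Si](C(C)C)(C(C)C)C(C)C)cc(I)c1OCc1ccccc1 | intermediate
5 | dimethyl malonate | COC(=O)CC(=O)OC | starting material
6 | dimethyl 2-[2-(benzyloxy)-3-methoxy-5-(triisopropylsilyloxymethyl)phenyl]malonate | COC(=O)C(C(=O)OC)c1cc(CO[Si](C(C)C)(C(C)C)C(C)C)cc(OC)c1OCc1ccccc1 | intermediate
7 | 2-[2-(benzyloxy)-3-methoxy-5-(triisopropylsilyloxymethyl)phenyl]malonic acid (not isolated) | OC(=O)C(C(O)=O)c1cc(CO[Si](C(C)C)(C(C)C)C(C)C)cc(OC)c1OCc1ccccc1 | intermediate
8 | 2-[2-(benzyloxy)-3-methoxy-5-(triisopropylsilyloxymethyl)phenyl]acetic acid | OC(=O)Cc1cc(CO[Si](C(C)C)(C(C)C)C(C)C)cc(OC)c1OCc1ccccc1 | intermediate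
9 | (S)-4-benzyl-2-oxazolidinone | O=C1N[C@@H](Cc2ccccc2)CO1 | starting material
10 | mixed anhydride of acid 8 and pivalic acid (not isolated) | CC(C)(C)C(=O)OC(=O)Cc1cc(CO[Si](C(C)C)(C(C)C)C(C)C)cc(OC)c1OCc1ccccc1 | intermediate
11 | (4S)-4-benzyl-3-{2-[2-(benzyloxy)-3-methoxy-5-(triisopropylsilyloxymethyl)phenyl]acetyl}oxazolidin-2-one | O=C(Cc1cc(CO[Si](C(C)C)(C(C)C)C(C)C)cc(OC)c1OCc1ccccc1)N1[C@@H](Cc2ccccc2)COC1=O | intermediate
12 | [4-(benzyloxy)-3-methoxyphenyl]methanol | COc1cc(CO)ccc1OCc1ccccc1 | starting material
13 | 4-(benzyloxy)-3-methoxybenzyl bromide | COc1cc(CBr)ccc1OCc1ccccc1 | intermediate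
14 | sodium (Z)-enolate of imide 11 (not isolated) | [Na+].[O-]/C(=C\c1cc(CO[Si](C(C)C)(C(C)C)C(C)C)cc(OC)c1OCc1ccccc1)N1[C@@H](Cc2ccccc2)COC1=O | intermediate
15 | (4S)-4-benzyl-3-[(2S)-2-[2-(benzyloxy)-3-methoxy-5-(triisopropylsilyloxymethyl)phenyl]-3-[4-(benzyloxy)-3-methoxyphenyl]propanoyl]oxazolidin-2-one | COc1cc(C[C@H](C(=O)N2[C@@H](Cc3ccccc3)COC2=O)c2cc(CO[Si](C(C)C)(C(C)C)C(C)C)cc(OC)c2OCc2ccccc2)ccc1OCc1ccccc1 | intermediate
16 | benzylic alcohol from 15 (silyl group removed; 2S) | COc1cc(C[C@H](C(=O)N2[C@@H](Cc3ccccc3)COC2=O)c2cc(CO)cc(OC)c2OCc2ccccc2)ccc1OCc1ccccc1 | intermediate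
17 | benzylic bromide from 16 (2S) | COc1cc(C[C@H](C(=O)N2[C@@H](Cc3ccccc3)COC2=O)c2cc(CBr)cc(OC)c2OCc2ccccc2)ccc1OCc1ccccc1 | intermediate
18 | lithium (Z)-enolate of imide 11 (not isolated) | [Li+].[O-]/C(=C\c1cc(CO[Si](C(C)C)(C(C)C)C(C)C)cc(OC)c1OCc1ccccc1)N1[C@@H](Cc2ccccc2)COC1=O | intermediate
19 | bis-imide: 17 joined through its CH2 to the α-carbon of 11 (both α-carbons S, both auxiliaries 4S) | COc1cc(C[C@H](C(=O)N2[C@@H](Cc3ccccc3)COC2=O)c2cc(C[C@H](C(=O)N3[C@@H](Cc4ccccc4)COC3=O)c3cc(CO[Si](C(C)C)(C(C)C)C(C)C)cc(OC)c3OCc3ccccc3)cc(OC)c2OCc2ccccc2)ccc1OCc1ccccc1 | intermediate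
20 | (S,S)-diol, tris-benzyl ether, arene E silyloxymethyl | COc1cc(C[C@H](CO)c2cc(C[C@H](CO)c3cc(CO[Si](C(C)C)(C(C)C)C(C)C)cc(OC)c3OCc3ccccc3)cc(OC)c2OCc2ccccc2)ccc1OCc1ccccc1 | intermediate
21 | (S,S)-triol, tris-benzyl ether, arene E hydroxymethyl | COc1cc(C[C@H](CO)c2cc(C[C@H](CO)c3cc(CO)cc(OC)c3OCc3ccccc3)cc(OC)c2OCc2ccccc2)ccc1OCc1ccccc1 | intermediate
22 | (S,S)-diol aldehyde, tris-benzyl ether | COc1cc(C[C@H](CO)c2cc(C[C@H](CO)c3cc(C=O)cc(OC)c3OCc3ccccc3)cc(OC)c2OCc2ccccc2)ccc1OCc1ccccc1 | intermediate
23 | open-chain (S,S)-triphenol diol aldehyde | COc1cc(C[C@H](CO)c2cc(C[C@H](CO)c3cc(C=O)cc(OC)c3O)cc(OC)c2O)ccc1O | intermediate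
24 | p-quinone methide of arene C, methide carbon = future C2', methide geometry undefined (not isolated) | COc1cc(C[C@H](CO)C2=CC(=C[C@H](CO)c3cc(C=O)cc(OC)c3O)C=C(OC)C2=O)ccc1O | intermediate
25 | phenol with ring D closed (2'R,3'S), ring B still open, 3S (not isolated) | COc1cc(C[C@H](CO)c2cc([C@@H]3Oc4c(OC)cc(C=O)cc4[C@H]3CO)cc(OC)c2O)ccc1O | intermediate
26 | p-quinone methide of ring A, methide carbon = future C2, methide geometry undefined (not isolated) | COC1=CC(=C[C@H](CO)c2cc([C@@H]3Oc4c(OC)cc(C=O)cc4[C@H]3CO)cc(OC)c2O)C=CC1=O | intermediate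
27 | (2R,3S,2'R,3'S)-bis(dihydrobenzofuran) C5' aldehyde | COc1cc([C@@H]2Oc3c(OC)cc([C@@H]4Oc5c(OC)cc(C=O)cc5[C@H]4CO)cc3[C@H]2CO)ccc1O | intermediate
28 | ethyl (triphenylphosphoranylidene)acetate | CCOC(=O)C=P(c1ccccc1)(c1ccccc1)c1ccccc1 | starting material
29 | ethyl (E)-3-aryl-acrylate at C5' of 27 | COc1cc([C@@H]2Oc3c(OC)cc([C@@H]4Oc5c(OC)cc(/C=C/C(=O)OCC)cc5[C@H]4CO)cc3[C@H]2CO)ccc1O | intermediate
30 | CNP0250921.1, (2R,3S,2'R,3'S), E-propenol | COc1cc([C@@H]2Oc3c(OC)cc([C@@H]4Oc5c(OC)cc(/C=C/CO)cc5[C@H]4CO)cc3[C@H]2CO)ccc1O | target

**Count**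

Total: 18 steps. Longest linear sequence: 17 steps (steps 1–6 and 8–18, from 5-iodovanillin); step 7 is a one-step side branch.

**Steps most likely to fail**

1. Step 16. A third hydride abstraction from an already closed ring (dehydrogenation to a benzofuran) may compete. The methides may also tautomerise to stilbenes or be captured between molecules before the phenol closes. Fallback: oxidation and ring closure are separated. Setting out from 23, DDQ in MeOH/CH2Cl2 at 0 °C should intercept each methide at once with solvent (the known benzylic methoxylation of 4-alkylphenols) and give the bis(benzylic methyl ether) F1, with any partly cyclised material carried along. After removal of the hydroquinone, catalytic CF3CO2H in CH2Cl2 at rt should ionise each ether with loss of methanol, in the absence of oxidant. The phenols then close both rings under equilibrating conditions to the trans,trans product, and the route is rejoined at 27.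

2. Step 11. Proton transfer from the α-position of the imide in 17 to enolate 18 may erode the C3 configuration and stall the alkylation, or the enolate may attack that imide carbonyl. Fallback: the first auxiliary is removed before the second alkylation. Setting out from 15, LiBH4 should give the primary alcohol F2, and t-BuCOCl/pyridine its pivalate F3. HF·pyridine then frees the benzylic alcohol F4, and CBr4/PPh3 gives the benzylic bromide F5. Alkylation of the lithium enolate 18, generated from 11 with LiN(SiMe3)2 as in step 11, with F5 should give the imide pivalate F6. LiAlH4 in THF at 0 °C then cleaves the auxiliary and the pivalate together, and the route is rejoined at 20.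

3. Step 15. Reduction of the aryl aldehyde (to the benzylic alcohol and on to the methyl group) may overtake cleavage of the last benzyl ether. Fallback: the reductive deprotection is replaced by Lewis-acid dealkylation. Setting out from 22, BCl3 with pentamethylbenzene in CH2Cl2 at −78 °C should remove the three benzyl groups as cations trapped by the scavenger. The methyl ethers and the aldehyde survive, and the alcohols are released from their borates on work-up. The route is rejoined at 23, and this detour makes no compound outside the list (F0).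

**Further compounds**

F1 | step 16 | bis(benzylic methyl ether) of 23 (OMe on the future C2 and C2', both epimers) | COc1cc(C(OC)[C@H](CO)c2cc(C(OC)[C@H](CO)c3cc(C=O)cc(OC)c3O)cc(OC)c2O)ccc1O
F2 | step 11 | (2S)-2-[2-(benzyloxy)-3-methoxy-5-(triisopropylsilyloxymethyl)phenyl]-3-[4-(benzyloxy)-3-methoxyphenyl]propan-1-ol | COc1cc(C[C@H](CO)c2cc(CO[Si](C(C)C)(C(C)C)C(C)C)cc(OC)c2OCc2ccccc2)ccc1OCc1ccccc1
F3 | step 11 | pivalate of F2 | COc1cc(C[C@H](COC(=O)C(C)(C)C)c2cc(CO[Si](C(C)C)(C(C)C)C(C)C)cc(OC)c2OCc2ccccc2)ccc1OCc1ccccc1
F4 | step 11 | benzylic alcohol from F3 | COc1cc(C[C@H](COC(=O)C(C)(C)C)c2cc(CO)cc(OC)c2OCc2ccccc2)ccc1OCc1ccccc1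
F5 | step 11 | benzylic bromide from F4 | COc1cc(C[C@H](COC(=O)C(C)(C)C)c2cc(CBr)cc(OC)c2OCc2ccccc2)ccc1OCc1ccccc1
F6 | step 11 | imide pivalate from F5 and 11 (new α-carbon S) | COc1cc(C[C@H](COC(=O)C(C)(C)C)c2cc(C[C@H](C(=O)N3[C@@H](Cc4ccccc4)COC3=O)c3cc(CO[Si](C(C)C)(C(C)C)C(C)C)cc(OC)c3OCc3ccccc3)cc(OC)c2OCc2ccccc2)ccc1OCc1ccccc1
F0 | step 15 | none | none
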